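Readings and results were computed for an exercise; scatter was added.

Keep the books on the partner, for delta and alpha charge less of it than of substrate.

| flask | substrate | partner | temperature | remark | time |
|---|---|---|---|---|---|
| Monday's | 15 mM | 4.5 mM | 75 °C | run made earlier |  |
| Tuesday's | 15 mM | 6.8 mM | 95 °C | run made earlier |  |
| Sunday's | 7.5 mM | 9 mM | 75 °C | run made earlier |  |
| delta | 15 mM | 9.00 mM | 110 °C |  | 2.5 d |
| alpha | 15 mM | 9.00 mM | 80 °C |  | 2.5 d |

- Monday's (time / d: intermediate / %, product / %): 1.25: 4, 0; 4.00: 14, 0; 6.00: 15, 1; 10.0: 19, 0; 15.0: 25, 1
- Tuesday's (time / d: intermediate / %, product / %): 0.417: 11, 1; 1.25: 24, 2; 2.00: 26, 2; 4.00: 30, 2; 5.00: 28, 3; 6.00: 29, 6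
- Sunday's (time / d: intermediate / %, product / %): 1.25: 10, 3; 5.00: 35, 2; 8.00: 47, 1; 12.0: 51, 1; 15.0: 59, 4

(scatter of a reading: 2 percentage points)

- the earlier runs were read with a standard deviation of 2 percentage points
- a reading or a percentage of product counts all its forms, free or not

1. the flask that comes out highest in amount of intermediate, in percent of the substrate charged, or "all alike" when all lie within 1.5 percentage points (delta / alpha / all alike)
2. intermediate at the end, in percent of the substrate charged, delta
3. intermediate at the end, in percent of the substrate charged, alpha

Write the balance of this limiting reagent, taking one partner per intermediate. Of the substrate charged, delta and alpha can turn at most 60.0% into intermediate and whatever follows it: this is the partner ceiling, the partner charge over the substrate charge. Test it on the readings. Monday's ceiling is 30.0%, and its last intermediate plus product is 26.0%. Tuesday's ceiling is 45.3%, against 35.0%.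

Now run delta slowly. In the first instants, substrate meets partner and intermediate appears. Tuesday's first reading, scatter included, puts the partner's half-life at 1.19 d with this much substrate, even at Tuesday's lower temperature. In the middle, expect making to slow as the partner falls and losses to begin: Tuesday's intermediate reads 28% to 30% from 4.00 d on, with product reading 2% to 6% and their sum under Tuesday's ceiling. At the end, 2.5 d is twice Tuesday's half-life, so expect delta past its peak and under the ceiling. Monday's reading at 4.00 d, taken the same way, gives the partner a half-life of 5.94 d, longer than the time allowed, so expect alpha, just warmer at 80 °C, still climbing. This reckoning names no winner.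

The forecast does: delta, with delta 26% and alpha 20%. “Delta is probably highest, but not by much.”

The flasks give delta 24.6% and alpha 24.3%, closer than the margin: all alike.

    substrate + partner → intermediate + by-product (k = 4.60 L mol⁻¹ h⁻¹, Ea = 71.0 kJ mol⁻¹)
    intermediate → product (k = 0.00830 h⁻¹, Ea = 121 kJ mol⁻¹)
    partner + product ⇌ idle adduct, settled at all times (K = 190 L mol⁻¹, ΔH = −64.0 kJ mol⁻¹)
    intermediate → decomposed reagent (k = 0.00980 h⁻¹, Ea = 128 kJ mol⁻¹)
    (constants at 110 °C)

Delta is not at rest at 2.50 d: taking each step net, it makes intermediate at 0.347 of the rate it uses it. At ten times the time, 25.0 d, delta's partner stands at 0% of its own charge and its intermediate at 0.00599%. The substrate consumed, 60.0%, meets the ceiling, split into product 27.5% and decomposed reagent 32.5%. Alpha, under the same ceiling, has consumed 56.4% of its substrate by then, with partner at 3.15% of its own charge and intermediate up to 41.3%.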